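## Structural features

The target is a linear tridepside of three 2-hydroxy-6-methylbenzoyl (orsellinate) units. Ring A carries the methyl ester on C1, O4 of ring A is acylated by the C1 carbonyl of ring B, and O4 of ring B is acylated by the C1 carbonyl of ring C, whose own O4 is a free phenol. There is no stereocentre, so every problem is one of regiochemistry among five phenolic oxygens and three acyl carbons. In each ring the 2-hydroxyl is hydrogen-bonded to the neighbouring ester carbonyl, which makes it much less nucleophilic than the 4-oxygen and lets it stay unprotected. The fragile groups are the two aryl ester (depside) links, which are cleaved or scrambled by hydroxide, alkoxides, amines and basic fluoride and can undergo photo-Fries rearrangement under short-wave ultraviolet light, and the easily oxidised resorcinol rings. The real difficulty is that each acyl carbon sits between an ortho oxygen and an ortho methyl group, so making a depside ester by acylation needs a fully protected, strongly activated acid and a later deprotection. Ring C has the pattern that a vinylketene and an oxygenated alkyne assemble directly: the ester carbon on C1, a hydroxyl on the adjacent C2, a second oxygen on C4 (1,3 to the first) and a methyl on C6. The key step uses this: C1 and C6 come from the alkene of an unsaturated diazoketone that already carries the ring B ester, C2 from its ketone carbon, C5 from its diazo carbon, and C3 and C4 from the alkyne.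

## Logic of the disconnections

**23 to 22.** The O–Si bond on O4 of ring C is cut. The benzannulation delivers ring C with O2 free and O4 silylated, so the silyl ether is the only protecting group left at the end. The forward step must remove it without generating a nucleophile (phenoxide, alkoxide) that could attack the three esters.

**22 to 13 and 17.** Four C–C bonds of ring C are cut: C5–C6, C2–C3, C4–C5 and C1–C2. This removes ring C completely and leaves an open-chain enoate on O4 of ring B, so the hindered ring B–ring C ester already exists before the ring is made and is never formed by acylation of a hindered acid. The forward step needs a light source that excites the diazoketone but not the aryl esters, and a [2+2] addition of one orientation. 13 is taken as the 2E isomer. A 2Z isomer would put the ester carbonyl next to the ketene in 18, where it can trap the ketene by oxa-6π closure to a 6-aryloxy-2-pyranone. It would also turn the ester inwards in the closure of 20, and it would have to be made through a cis half ester that expels the phenol of 6 by anhydride formation once its carboxyl group is activated.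

**17 to 14 and 15, through 16.** The O–Si bond and the C–C bond of the alkyne are cut. The two-carbon ynolate 16 comes from a one-carbon ester and a one-carbon carbenoid in one flask. The forward step must silylate 16 on oxygen and not on carbon, which calls for a bulky chlorosilane.

**13 to 6 and 12.** The ester C–O bond between O4 of ring B and C1 of the pentenoate chain is cut. The diazo group is then made on a small molecule, and the most fragile bond of 13, an unhindered aryl enoate, is formed last under mildly basic conditions. The forward step must pick the one non-chelated phenol of 6 out of three and must activate the carboxylate without protonating the diazo carbon.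

**12 to 11 to 9 to 7 and 8.** The O–K bond (O–CH3 in 11), the C–N bond of the diazo group and the C2=C3 alkene are cut in turn. The diazo group is introduced by diazo transfer to the methyl ketone rather than by acylating diazomethane, because diazomethane would add as a 1,3-dipole to an alkene flanked by two carbonyl groups. The alkene is made by a Wittig reaction that sets the E geometry from two simple commercial compounds.

**6 to 5 to 3 and 4, and 3 to 1.** The two benzyl C–O bonds, then the ester C–O bond between O4 of ring A and the C1 carbonyl of ring B, then the benzyl groups of 3 are cut. This is the one classical depside esterification of the route. It needs both phenols of the acid masked, and it relies on the chelated 2-hydroxyl of 4 staying unreactive.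

## Other disconnections considered

**Alternative 1:** The cut opens ring B at C1–C6 and C2–C3. It leads to a 6-methyl-2-pyranone carrying the protected ring C acid as an ester on its 4-oxygen (A2) and to the 3-methoxypropiolate ester of the 2-O-benzyl ring A phenol (A3). Forward, A2 would be the diene and A3 the dienophile in a Diels–Alder reaction, and the bridged lactone adduct would aromatise by decarboxylative cycloreversion to the fully protected tridepside A1, which has a methyl ether on O2 of ring B.
- In its favour: the plan is convergent. Both ester bonds are made on unhindered partners, so no hindered benzoate esterification is needed; this is better than the chosen plan, where step 2 is such an esterification. The polarity of the push–pull alkyne matches the nucleophilic C3 of the pyranone, so the orientation should be right. No diazo compound or lamp is needed, which is better on hazard.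
- Against it: 2-pyranones are reluctant dienes and a donor-substituted propiolate is a deactivated dienophile, so long, strong heating is to be expected. Under it the enol ester of A2 could transfer its acyl group and A3 could decompose. A1 then needs hydrogenolysis of three benzyl ethers and a selective Lewis-acid cleavage of the ring B methyl ether next to two aryl esters, two operations against one desilylation.
- Comparison: in structure it builds the central ring between two finished rings, while the chosen plan grows the terminal ring on a finished didepside. In mechanism it forms two C–C bonds in a thermal [4+2]/retro-[4+2] pair, against four in a photochemical–thermal cascade. In step count it is expected to be equal or slightly longer, because A2 and A3 both need protected arenes and the end game is longer.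

**Alternative 2:** The three C2–O bonds are cut, which leads to tridepside A5, lacking all three 2-hydroxyls and carrying an acetate on O4 of ring C. The forward step would be a threefold carbonyl-directed ortho C–H oxygenation, for instance with Pd(OAc)2 or [RuCl2(p-cymene)]2 and K2S2O8 in CF3CO2H/(CF3CO)2O, to give A4.
- In its favour: each benzoyl ring has one free ortho C–H only, so the site on each ring is unambiguous. A5 can be made from mono-ortho-substituted acids without phenol protection. The plan is clearly the shortest, and on step economy it is better than the chosen one. The final unmasking (aryl acetate against silyl ether) is equal in count.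
- Against it: ester carbonyls are weak directing groups for divalent palladium or ruthenium. The reaction must succeed three times on one molecule. The acidic, oxidising medium threatens the aryl esters by acidolysis and acyl exchange. The phenols formed are more easily oxidised than the arenes they come from, and the aryloxy side of each ester offers competing C–H bonds.
- Comparison: in structure it keeps the whole skeleton and changes only the oxidation level. In mechanism it depends on catalyst control of a weakly directed C–H metalation, while the chosen plan depends on a pericyclic cascade whose orientation follows from polarity. Step economy favours the alternative; predictability of the key step favours the chosen plan.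

**Alternative 3:** The cut opens ring B at C1–C2 and C5–C6 and leads to the electron-rich diene A7 and the but-2-ynoate ester A8 of 4. Forward, a Diels–Alder reaction would join the unsubstituted diene terminus to the methyl-bearing alkyne carbon and the ketene acetal terminus to the ester-bearing carbon. Elimination of one acetal methoxy group would aromatise the adduct, and desilylation would give didepside A6, with a free 4-hydroxyl and a 2-methyl ether on ring B.
- In its favour: the orientation of such ketene acetal dienes towards alkynoates follows from polarity and is well established. The reaction is thermal. The hindered ring A–ring B ester exists beforehand as an unhindered alkynoate, the same advantage the chosen plan has for ring C (equal). A6 would be reached in two steps from 4, shorter than the three steps to 6 (better).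
- Against it: it solves ring B and not ring C. The ring C acyl group must still be attached by a hindered esterification with a protected acid such as 3 and then deprotected, and the ring B methyl ether must be cleaved by a Lewis acid in the presence of two aryl esters. A7 is moisture-sensitive, a 3-methyl alkynoate is a sluggish dienophile, and the chelated phenol of A8 may protonate the ketene acetal.
- Comparison: in structure it shifts the problem one ring inwards. In mechanism it forms two C–C bonds against four. In total step count it is expected to be equal or slightly longer once ring C and the demethylation are added.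

Key step: step 9

Remark on the chemistry: diazoketone 13 is made as the 2E isomer (ester trans to the diazoacetyl group); its connectivity is unchanged and the alkene geometry disappears in ring C.

## Route

Step 1
Reactants: 1 orsellinic acid (2,4-dihydroxy-6-methylbenzoic acid)
Product: 3 2,4-bis(benzyloxy)-6-methylbenzoic acid, via tribenzyl ester 2 (not isolated)
Conditions: BnBr, K2CO3, DMSO, 40 °C; then KOH, H2O, 90 °C; 2 M HCl
Reagents that add atoms: benzyl bromide, BrCc1ccccc1; potassium hydroxide, [K+].[OH-]
Why: Williamson O-benzylation of both phenols and the carboxylate, then saponification of the hindered benzyl ester by KOH in hot aqueous DMSO in the same flask; the aryl benzyl ethers are inert to hydroxide.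

Step 2
Reactants: 3 2,4-bis(benzyloxy)-6-methylbenzoic acid; 4 methyl orsellinate (methyl 2,4-dihydroxy-6-methylbenzoate)
Product: 5 methyl 4-[2,4-bis(benzyloxy)-6-methylbenzoyloxy]-2-hydroxy-6-methylbenzoate
Conditions: (CF3CO)2O, toluene, rt
Reagents that add atoms: none
Why: Depside esterification through the mixed aroyl trifluoroacetic anhydride; the electron-rich aroyl group is transferred to the free 4-hydroxyl of 4, while its 2-hydroxyl, hydrogen-bonded to the methyl ester, should not be acylated.

Step 3
Reactants: 5 methyl 4-[2,4-bis(benzyloxy)-6-methylbenzoyloxy]-2-hydroxy-6-methylbenzoate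
Product: 6 methyl lecanorate (methyl 4-(2,4-dihydroxy-6-methylbenzoyloxy)-2-hydroxy-6-methylbenzoate)
Conditions: H2 (1 atm), 10% Pd/C, EtOAc, rt
Reagents that add atoms: none
Why: Hydrogenolysis of the two benzyl ethers; the aryl ester and the methyl ester are inert and nothing else in the molecule is reducible.

Step 4
Reactants: 7 butane-2,3-dione; 8 methyl (triphenylphosphoranylidene)acetate
Product: 9 methyl (E)-3-methyl-4-oxopent-2-enoate
Conditions: CH2Cl2, 0 °C to rt
Reagents that add atoms: none
Why: Wittig olefination of one carbonyl of the activated 1,2-diketone by a stabilised ylide; a small excess of 7 limits double olefination, and the stabilised ylide should favour the E alkene (ester trans to acetyl), which is also the more stable isomer.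

Step 5
Reactants: 9 methyl (E)-3-methyl-4-oxopent-2-enoate
Product: 11 methyl (E)-5-diazo-3-methyl-4-oxopent-2-enoate, via trifluoroacetyl diketone 10 (not isolated)
Conditions: LiN(SiMe3)2, THF, −78 °C; CF3CO2CH2CF3, −78 °C; 5% HCl; then MsN3, Et3N, H2O (1 equiv), MeCN, rt
Reagents that add atoms: methanesulfonyl azide, CS(=O)(=O)N=[N+]=[N-]
Why: Detrifluoroacetylative diazo transfer (a Regitz-type deacylative diazo transfer): the kinetic enolate of the methyl ketone is C-trifluoroacetylated, and the activated 1,3-diketone 10 takes the diazo group from the sulfonyl azide with loss of the trifluoroacetyl group. This avoids diazomethane, which would undergo 1,3-dipolar cycloaddition with the doubly activated alkene.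

Step 6
Reactants: 11 methyl (E)-5-diazo-3-methyl-4-oxopent-2-enoate
Product: 12 potassium (E)-5-diazo-3-methyl-4-oxopent-2-enoate
Conditions: KOSiMe3 (1.0 equiv), THF, 0 °C to rt; filter
Reagents that add atoms: potassium trimethylsilanolate, [K+].[O-][Si](C)(C)C
Why: Anhydrous methyl ester cleavage by potassium trimethylsilanolate gives the carboxylate salt directly, so the acid-labile diazoketone never meets a free carboxylic acid or aqueous acid.

Step 7
Reactants: 6 methyl lecanorate; 12 potassium (E)-5-diazo-3-methyl-4-oxopent-2-enoate
Product: 13 methyl 4-{4-[(2E)-5-diazo-3-methyl-4-oxopent-2-enoyloxy]-2-hydroxy-6-methylbenzoyloxy}-2-hydroxy-6-methylbenzoate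
Conditions: 2,4,6-Cl3C6H2COCl, 18-crown-6 (cat.), THF, 0 °C; then 6, Et3N, DMAP (cat.), 0 °C
Reagents that add atoms: none
Why: Yamaguchi esterification: the carboxylate forms a mixed anhydride with the hindered aroyl chloride, and DMAP transfers the unhindered enoyl group to the only non-chelated phenol of 6 (O4 of ring B). The two 2-hydroxyls are hydrogen-bonded to ester carbonyls and should stay free, and the basic medium protects the diazo group.

Step 8
Reactants: 14 ethyl formate; 15 chlorotriisopropylsilane
Product: 17 (triisopropylsilyloxy)acetylene, via lithium ethynolate 16 (not isolated)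
Conditions: CH2Br2, lithium 2,2,6,6-tetramethylpiperidide, THF, −78 °C; 14; LiN(SiMe3)2; n-BuLi, −78 °C to rt; 15, −78 °C to rt
Reagents that add atoms: dibromomethane, BrCBr
Why: Kowalski ester homologation stopped at the ynolate: dibromomethyllithium adds to the formate, and the dibromo enolate undergoes Br–Li exchange and a 1,2-hydride shift with loss of LiBr to give 16. The bulky chlorosilane then silylates 16 on oxygen rather than on carbon.

Step 9
Reactants: 13 methyl 4-{4-[(2E)-5-diazo-3-methyl-4-oxopent-2-enoyloxy]-2-hydroxy-6-methylbenzoyloxy}-2-hydroxy-6-methylbenzoate; 17 (triisopropylsilyloxy)acetylene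
Product: 22 methyl 2-hydroxy-4-{2-hydroxy-4-[2-hydroxy-6-methyl-4-(triisopropylsilyloxy)benzoyloxy]-6-methylbenzoyloxy}-6-methylbenzoate, via vinylketene 18 (not isolated), via cyclobutenone 19 (not isolated), via dienylketene 20 (not isolated), via cyclohexadienone 21 (not isolated)
Conditions: 17 (2 equiv), hν (405 nm LEDs), ClCH2CH2Cl, 20 °C; then 80 °C
Reagents that add atoms: none
Why: Light of 405 nm excites only the diazoketone, not the salicylate-type aryl esters, so photo-Fries cleavage is avoided; Wolff rearrangement moves the methyl-bearing alkene carbon from the carbonyl carbon to the diazo carbon as N2 leaves, which forms C5–C6 of ring C and gives vinylketene 18. The ketene C=C of 18 adds to the electron-rich alkyne 17 in a [2+2] cycloaddition (C2–C3 and C4–C5); the electrophilic ketene carbonyl carbon bonds to the unsubstituted, nucleophilic alkyne carbon because the siloxy oxygen stabilises positive charge on the other one, and this alone places the two oxygens 1,3. At 80 °C cyclobutenone 19 opens by 4π conrotatory electrocyclic ring opening to dienylketene 20, and 6π disrotatory electrocyclisation of 20 closes the only new ring, the six-membered ring C, through the C1–C2 bond; enolisation of dienone 21 then gives the phenol, driven by aromaticity and the hydrogen bond to the ester carbonyl. The closest known reaction type is the Danheiser benzannulation of α,β-unsaturated α′-diazoketones with siloxyalkynes. No stereocentre remains, since the sp3 carbons of 19 and 21 are transient and are erased on aromatisation. The E geometry of 13 keeps the aryl ester trans to the ketene, so the ester carbonyl cannot capture the ketene by oxa-6π closure to a 2-pyranone, and the ester points outwards in the 6π closure. The chelated 2-hydroxyls of rings A and B are poor nucleophiles and, with an excess of 17 present, are not expected to intercept the ketenes.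

Step 10
Reactants: 22 methyl 2-hydroxy-4-{2-hydroxy-4-[2-hydroxy-6-methyl-4-(triisopropylsilyloxy)benzoyloxy]-6-methylbenzoyloxy}-6-methylbenzoate
Product: 23 methyl 4-{4-[(2,4-dihydroxy-6-methylbenzoyl)oxy]-2-hydroxy-6-methylbenzoyl}oxy-2-hydroxy-6-methylbenzoate (CNP0212402.0)
Conditions: HF·pyridine, pyridine, THF, 0 °C to rt
Reagents that add atoms: none
Why: Fluoride cleavage of the aryl silyl ether under buffered acidic conditions, in which no phenoxide or other nucleophile forms that could transesterify the two depside esters or the methyl ester.

## Compound list

1 | orsellinic acid (2,4-dihydroxy-6-methylbenzoic acid) | Cc1cc(O)cc(O)c1C(=O)O | starting material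
2 | benzyl 2,4-bis(benzyloxy)-6-methylbenzoate | Cc1cc(OCc2ccccc2)cc(OCc2ccccc2)c1C(=O)OCc1ccccc1 | intermediate
3 | 2,4-bis(benzyloxy)-6-methylbenzoic acid | Cc1cc(OCc2ccccc2)cc(OCc2ccccc2)c1C(=O)O | intermediate
4 | methyl orsellinate (methyl 2,4-dihydroxy-6-methylbenzoate) | COC(=O)c1c(C)cc(O)cc1O | starting material
5 | methyl 4-[2,4-bis(benzyloxy)-6-methylbenzoyloxy]-2-hydroxy-6-methylbenzoate | COC(=O)c1c(C)cc(OC(=O)c2c(C)cc(OCc3ccccc3)cc2OCc2ccccc2)cc1O | intermediate
6 | methyl lecanorate (methyl 4-(2,4-dihydroxy-6-methylbenzoyloxy)-2-hydroxy-6-methylbenzoate) | COC(=O)c1c(C)cc(OC(=O)c2c(C)cc(O)cc2O)cc1O | intermediate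
7 | butane-2,3-dione | CC(=O)C(C)=O | starting material
8 | methyl (triphenylphosphoranylidene)acetate | COC(=O)C=P(c1ccccc1)(c1ccccc1)c1ccccc1 | starting material
9 | methyl (E)-3-methyl-4-oxopent-2-enoate | COC(=O)/C=C(\C)C(C)=O | intermediate
10 | methyl (E)-7,7,7-trifluoro-3-methyl-4,6-dioxohept-2-enoate | COC(=O)/C=C(\C)C(=O)CC(=O)C(F)(F)F | intermediate
11 | methyl (E)-5-diazo-3-methyl-4-oxopent-2-enoate | COC(=O)/C=C(\C)C(=O)C=[N+]=[N-] | intermediate
12 | potassium (E)-5-diazo-3-methyl-4-oxopent-2-enoate | [K+].[O-]C(=O)/C=C(\C)C(=O)C=[N+]=[N-] | intermediate
13 | methyl 4-{4-[(2E)-5-diazo-3-methyl-4-oxopent-2-enoyloxy]-2-hydroxy-6-methylbenzoyloxy}-2-hydroxy-6-methylbenzoate | COC(=O)c1c(C)cc(OC(=O)c2c(C)cc(OC(=O)/C=C(\C)C(=O)C=[N+]=[N-])cc2O)cc1O | intermediate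
14 | ethyl formate | CCOC=O | starting material
15 | chlorotriisopropylsilane | CC(C)[Si](Cl)(C(C)C)C(C)C | starting material
16 | lithium ethynolate | [Li+].[O-]C#C | intermediate
17 | (triisopropylsilyloxy)acetylene | C#CO[Si](C(C)C)(C(C)C)C(C)C | intermediate
18 | vinylketene: ring B O4 ester of 6 with (2E)-3-methyl-5-oxopenta-2,4-dienoic acid | COC(=O)c1c(C)cc(OC(=O)c2c(C)cc(OC(=O)/C=C(\C)C=C=O)cc2O)cc1O | intermediate
19 | cyclobutenone: ring B O4 ester of 6 with (E)-3-[4-oxo-2-(triisopropylsilyloxy)cyclobut-2-en-1-yl]but-2-enoic acid (racemic at the ring CH) | COC(=O)c1c(C)cc(OC(=O)c2c(C)cc(OC(=O)/C=C(\C)C3C(=O)C=C3O[Si](C(C)C)(C(C)C)C(C)C)cc2O)cc1O | intermediate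
20 | dienylketene: ring B O4 ester of 6 with (2E,4E)-3-methyl-7-oxo-5-(triisopropylsilyloxy)hepta-2,4,6-trienoic acid | COC(=O)c1c(C)cc(OC(=O)c2c(C)cc(OC(=O)/C=C(\C)/C=C(\C=C=O)O[Si](C(C)C)(C(C)C)C(C)C)cc2O)cc1O | intermediate
21 | cyclohexadienone: ring B O4 ester of 6 with 2-methyl-6-oxo-4-(triisopropylsilyloxy)cyclohexa-2,4-diene-1-carboxylic acid (racemic at C1) | COC(=O)c1c(C)cc(OC(=O)c2c(C)cc(OC(=O)C3C(C)=CC(O[Si](C(C)C)(C(C)C)C(C)C)=CC3=O)cc2O)cc1O | intermediate
22 | methyl 2-hydroxy-4-{2-hydroxy-4-[2-hydroxy-6-methyl-4-(triisopropylsilyloxy)benzoyloxy]-6-methylbenzoyloxy}-6-methylbenzoate | COC(=O)c1c(C)cc(OC(=O)c2c(C)cc(OC(=O)c3c(C)cc(O[Si](C(C)C)(C(C)C)C(C)C)cc3O)cc2O)cc1O | intermediate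
23 | methyl 4-{4-[(2,4-dihydroxy-6-methylbenzoyl)oxy]-2-hydroxy-6-methylbenzoyl}oxy-2-hydroxy-6-methylbenzoate (CNP0212402.0) | COC(=O)c1c(C)cc(OC(=O)c2c(C)cc(OC(=O)c3c(C)cc(O)cc3O)cc2O)cc1O | target

## Step count and least certain steps

Total step count: 10. Longest linear sequence: 6 steps (steps 1, 2, 3, 7, 9, 10 from 1; equally steps 4, 5, 6, 7, 9, 10 from 7 and 8).

**Step 9 (key step).** The most likely failure is loss of ketene 18 before it meets the alkyne: capture by a phenolic hydroxyl of a second molecule, ketene dimerisation, or light-induced E to Z isomerisation of the enoate followed by oxa-6π closure onto the ester carbonyl. These can compete because the [2+2] step is bimolecular and the Wolff rearrangement may be slow at 405 nm, where the diazoketone absorbs weakly. Incomplete thermal opening of 19 is a smaller risk. Fallback: the benzannulation is given up and ring C is attached as a finished unit. The fallback sets out from 6 and 3, which are joined at O4 of ring B by the mixed-anhydride esterification of step 2 ((CF3CO)2O, toluene) to give methyl 4-{4-[2,4-bis(benzyloxy)-6-methylbenzoyloxy]-2-hydroxy-6-methylbenzoyloxy}-2-hydroxy-6-methylbenzoate F1. Hydrogenolysis of F1 (H2, Pd/C) comes back to the route at 23.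

**Step 8.** The tetrahedral adduct of the formate may collapse to the aldehyde before enolisation and take up a second carbenoid. Silylation may go partly on carbon to a silylketene, and the small, volatile product may be lost on isolation. Fallback: the ynolate is made by ring fragmentation instead of homologation. The fallback sets out from 15: 3-phenylisoxazole F2 is lithiated at C5 with n-BuLi in THF at −78 °C and fragments to benzonitrile and the ynolate, which comes back to the route at 16 and is silylated with 15 to give 17.

**Step 7.** The diazo group may be lost during carboxyl activation through traces of acid or chloride, phenoxide may add in conjugate fashion to the enoate, or a second phenol may be acylated; the acyl donor is both an activated Michael acceptor and a diazoketone. Fallback: the acylation is run before the diazo group exists. The fallback sets out from 9 and 6: KOSiMe3 converts 9 into potassium (E)-3-methyl-4-oxopent-2-enoate F3, and Yamaguchi esterification of F3 with 6 gives the ring B O4 keto ester F4. The diazo transfer of step 5 is then applied to F4, with enough LiN(SiMe3)2 to cover the two phenols, through the trifluoroacetyl diketone F5, and comes back to the route at 13.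

**Step 5.** Enolisation may take place in part at the C3 methyl group (γ to the ester), or the enolate may add to unreacted enone, since 9 is a strong Michael acceptor. Fallback: the diazo group is introduced without a strong base. The fallback sets out from 9, which is condensed with Me2NCH(OMe)2 to the enaminone methyl (2E,5E)-6-(dimethylamino)-3-methyl-4-oxohexa-2,5-dienoate F6. Regitz-type diazo transfer from MsN3 to F6 (cycloaddition, then cycloreversion that releases the N-sulfonyl formamidine) comes back to the route at 11.

## Further compounds

F1 | step 9 | methyl 4-{4-[2,4-bis(benzyloxy)-6-methylbenzoyloxy]-2-hydroxy-6-methylbenzoyloxy}-2-hydroxy-6-methylbenzoate | COC(=O)c1c(C)cc(OC(=O)c2c(C)cc(OC(=O)c3c(C)cc(OCc4ccccc4)cc3OCc3ccccc3)cc2O)cc1O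
F2 | step 8 | 3-phenylisoxazole | c1ccc(cc1)-c1ccon1
F3 | step 7 | potassium (E)-3-methyl-4-oxopent-2-enoate | [K+].[O-]C(=O)/C=C(\C)C(C)=O
F4 | step 7 | methyl 2-hydroxy-4-{2-hydroxy-6-methyl-4-[(2E)-3-methyl-4-oxopent-2-enoyloxy]benzoyloxy}-6-methylbenzoate | COC(=O)c1c(C)cc(OC(=O)c2c(C)cc(OC(=O)/C=C(\C)C(C)=O)cc2O)cc1O
F5 | step 7 | methyl 2-hydroxy-4-{2-hydroxy-6-methyl-4-[(2E)-7,7,7-trifluoro-3-methyl-4,6-dioxohept-2-enoyloxy]benzoyloxy}-6-methylbenzoate | COC(=O)c1c(C)cc(OC(=O)c2c(C)cc(OC(=O)/C=C(\C)C(=O)CC(=O)C(F)(F)F)cc2O)cc1O
F6 | step 5 | methyl (2E,5E)-6-(dimethylamino)-3-methyl-4-oxohexa-2,5-dienoate | COC(=O)/C=C(\C)C(=O)/C=C/N(C)C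
A1 | alternative 1 | methyl 2-(benzyloxy)-4-{4-[2,4-bis(benzyloxy)-6-methylbenzoyloxy]-2-methoxy-6-methylbenzoyloxy}-6-methylbenzoate | COC(=O)c1c(C)cc(OC(=O)c2c(C)cc(OC(=O)c3c(C)cc(OCc4ccccc4)cc3OCc3ccccc3)cc2OC)cc1OCc1ccccc1
A2 | alternative 1 | 6-methyl-2-oxo-2H-pyran-4-yl 2,4-bis(benzyloxy)-6-methylbenzoate | Cc1cc(OC(=O)c2c(C)cc(OCc3ccccc3)cc2OCc2ccccc2)cc(=O)o1
A3 | alternative 1 | methyl 2-(benzyloxy)-4-(3-methoxyprop-2-ynoyloxy)-6-methylbenzoate | COC#CC(=O)Oc1cc(C)c(C(=O)OC)c(OCc2ccccc2)c1
A4 | alternative 2 | methyl 4-{4-[4-(acetyloxy)-2-hydroxy-6-methylbenzoyloxy]-2-hydroxy-6-methylbenzoyloxy}-2-hydroxy-6-methylbenzoate | COC(=O)c1c(C)cc(OC(=O)c2c(C)cc(OC(=O)c3c(C)cc(OC(C)=O)cc3O)cc2O)cc1O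
A5 | alternative 2 | methyl 4-{4-[4-(acetyloxy)-2-methylbenzoyloxy]-2-methylbenzoyloxy}-2-methylbenzoate | COC(=O)c1c(C)cc(OC(=O)c2c(C)cc(OC(=O)c3c(C)cc(OC(C)=O)cc3)cc2)cc1
A6 | alternative 3 | methyl 2-hydroxy-4-(4-hydroxy-2-methoxy-6-methylbenzoyloxy)-6-methylbenzoate | COC(=O)c1c(C)cc(OC(=O)c2c(C)cc(O)cc2OC)cc1O
A7 | alternative 3 | 1,1-dimethoxy-3-(trimethylsilyloxy)buta-1,3-diene | COC(OC)=CC(=C)O[Si](C)(C)C
A8 | alternative 3 | methyl 4-(but-2-ynoyloxy)-2-hydroxy-6-methylbenzoate | CC#CC(=O)Oc1cc(C)c(C(=O)OC)c(O)c1
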